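**Retrosynthetic overview**
- The target comes from a tetra-silyl ether by global desilylation; its C6 prenyl group comes from an aryl bromide (Li–Br exchange, Cu-catalysed prenylation).
- The dihydropyran ring (ring C) and the C3 stereocentre come from a bromo-prenyl-resorcinol by a phenol-directed asymmetric epoxidation/6-endo ring closure (the new step). The bromine marks the second prenyl site, so the two sides of ring A never compete.
- That resorcinol comes from a ring A dibromide (mono Li–Br exchange/prenylation, then MOM removal), made by double bromination of a bibenzyl para to the ring A oxygens.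
- The bibenzyl comes from a ring B styrene (from 3,4-dihydroxybenzaldehyde) and a ring A aryl bromide (from 5-bromoresorcinol) by hydroboration/B-alkyl Suzuki coupling.
- Ring order: rings A and B are bought as arenes; ring C is the only ring formed (step 8).

Assumption and abbreviations: the target is (3R) as drawn; MOM = methoxymethyl, TBS = tert-butyldimethylsilyl, TIPS = triisopropylsilyl, TES = triethylsilyl, 9-BBN = 9-borabicyclo[3.3.1]nonane, CSA = camphorsulfonic acid, BHA ligand = N,N'-(trans-cyclohexane-1,2-diyl)bis(N-hydroxy-2,2-diphenylacetamide).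

**Step 1**
Reactants: 1 5-bromoresorcinol
Product: 2 1-bromo-3,5-bis(MOMO)benzene
Conditions: MOMCl (2.6 equiv), i-Pr2NEt (3 equiv), CH2Cl2, 0 °C → rt
Reagents that add atoms: chloromethyl methyl ether (MOMCl), COCCl
Why: Williamson-type O-alkylation of both phenols gives acetal ethers that later stabilise the ortho-aryllithium and survive NBS and the cross-coupling.

**Step 2**
Reactants: 3 3,4-dihydroxybenzaldehyde
Product: 4 3,4-bis(TBSO)benzaldehyde
Conditions: TBSCl (2.4 equiv), imidazole (5 equiv), DMF, rt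
Reagents that add atoms: tert-butyldimethylsilyl chloride (TBSCl), CC(C)(C)[Si](C)(C)Cl
Why: Imidazole-promoted silylation protects the catechol as a bis-silyl ether that is inert to organolithiums at −78 °C and is removed by fluoride at the end without touching a prenyl group.

**Step 3**
Reactants: 4 3,4-bis(TBSO)benzaldehyde
Product: 5 3,4-bis(TBSO)styrene
Conditions: Ph3PCH3Br (1.3 equiv), n-BuLi (1.25 equiv), THF, 0 °C; then 4, 0 °C → rt
Reagents that add atoms: methyltriphenylphosphonium bromide, C[P+](c1ccccc1)(c1ccccc1)c1ccccc1.[Br-]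
Why: Wittig methylenation of the non-enolisable aryl aldehyde with the preformed ylide gives the styrene.

**Step 4**
Reactants: 5 3,4-bis(TBSO)styrene; 2 1-bromo-3,5-bis(MOMO)benzene
Product: 7 1-[2-(3,4-bis(TBSO)phenyl)ethyl]-3,5-bis(MOMO)benzene, via B-alkyl-9-BBN adduct 6 (not isolated)
Conditions: 9-BBN (1.2 equiv), THF, rt; then 2, Pd(dppf)Cl2 (5 mol %), K3PO4 (3 equiv, 3 M aq), THF, 50 °C
Reagents that add atoms: none
Why: Anti-Markovnikov hydroboration of the styrene followed by B-alkyl Suzuki–Miyaura coupling forms the sp3–sp2 bond of the bibenzyl bridge directly, so no alkene has to be hydrogenated later.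

**Step 5**
Reactants: 7 1-[2-(3,4-bis(TBSO)phenyl)ethyl]-3,5-bis(MOMO)benzene
Product: 8 2,4-dibromo-3-[2-(3,4-bis(TBSO)phenyl)ethyl]-1,5-bis(MOMO)benzene
Conditions: NBS (2.05 equiv), MeCN, 0 °C → rt, dark
Reagents that add atoms: N-bromosuccinimide (NBS), O=C1CCC(=O)N1Br
Why: Electrophilic aromatic bromination goes twice on ring A at the two positions para to one OMOM and ortho to the other (the site between the two OMOM groups is slowest), while ring B, with no pair of cooperating oxygens and bulky silyloxy groups, reacts far more slowly.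

**Step 6**
Reactants: 8 2,4-dibromo-3-[2-(3,4-bis(TBSO)phenyl)ethyl]-1,5-bis(MOMO)benzene
Product: 10 2-bromo-3-[2-(3,4-bis(TBSO)phenyl)ethyl]-1,5-bis(MOMO)-4-(3-methylbut-2-enyl)benzene, via aryllithium 9 (not isolated)
Conditions: n-BuLi (1.05 equiv), THF, −78 °C; CuBr·SMe2 (20 mol %); prenyl bromide (1.5 equiv), −78 → 0 °C
Reagents that add atoms: prenyl bromide (1-bromo-3-methylbut-2-ene), CC(C)=CCBr
Why: Lithium–bromine exchange with one equivalent of n-BuLi stops at the OMOM-chelated mono-aryllithium (a second exchange would need a dianion), and copper-catalysed SN2 allylation gives the linear prenyl arene.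

**Step 7**
Reactants: 10 2-bromo-3-[2-(3,4-bis(TBSO)phenyl)ethyl]-1,5-bis(MOMO)-4-(3-methylbut-2-enyl)benzene
Product: 11 4-bromo-5-[2-(3,4-bis(TBSO)phenyl)ethyl]-6-(3-methylbut-2-enyl)benzene-1,3-diol
Conditions: ZnBr2 (2 equiv), n-PrSH (4 equiv), CH2Cl2, 0 °C, 10 min
Reagents that add atoms: none
Why: ZnBr2-assisted thiolysis of the formaldehyde acetals cleaves both aryl MOM ethers within minutes under non-protic conditions that leave the prenyl alkene, the aryl bromide and the aryl silyl ethers alone.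

**Step 8**
Reactants: 11 4-bromo-5-[2-(3,4-bis(TBSO)phenyl)ethyl]-6-(3-methylbut-2-enyl)benzene-1,3-diol
Product: 13 (3R)-6-bromo-5-[2-(3,4-bis(TBSO)phenyl)ethyl]-2,2-dimethylchromane-3,7-diol, via epoxide 12 (not isolated)
Conditions: Hf(OtBu)4 (10 mol %), BHA ligand (12 mol %, enantiomer giving 3R), cumene hydroperoxide (1.5 equiv), 4 Å MS, toluene, 0 °C; then CSA (10 mol %), CH2Cl2, 0 °C
Reagents that add atoms: cumene hydroperoxide, CC(C)(OO)c1ccccc1
Why: Proposed new method: the phenol next to the prenyl group exchanges onto the tetravalent hafnium centre that carries the C2-symmetric bishydroxamate and the η2-bound cumyl peroxide, so oxygen is delivered intramolecularly to one face of the alkene held four and five atoms from the phenolic oxygen (the geometry of a bishomoallylic alcohol, rigidified by the arene) to give (R)-epoxide 12, which the same phenol then opens at the tertiary carbon under acid (6-endo, Markovnikov) so the carbinol carbon is untouched and C3 comes out R; the closest known reaction type is the hafnium- or zirconium-bishydroxamic acid epoxidation of homoallylic and bishomoallylic alcohols, here extended to a phenol as directing group and coupled to the ring closure; the facial sense cannot be predicted with certainty, so it is checked on 13 by Mosher ester analysis and one calibration run settles which enantiomer of the ligand is used.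

**Step 9**
Reactants: 13 (3R)-6-bromo-5-[2-(3,4-bis(TBSO)phenyl)ethyl]-2,2-dimethylchromane-3,7-diol
Product: 15 (3R)-6-bromo-5-[2-(3,4-bis(TBSO)phenyl)ethyl]-2,2-dimethyl-3-(TESO)-7-(TIPSO)chromane, via 7-O-TIPS ether 14 (not isolated)
Conditions: TIPSCl (1.1 equiv), imidazole (4 equiv), DMF, 0 °C → rt; then TESCl (1.5 equiv), rt
Reagents that add atoms: triisopropylsilyl chloride (TIPSCl), CC(C)[Si](Cl)(C(C)C)C(C)C; triethylsilyl chloride (TESCl), CC[Si](Cl)(CC)CC
Why: Silylation in order of nucleophilicity caps the phenol with TIPS (which resists 1,3 O-to-C shift to an ortho-lithio carbon at −78 °C) and then the hindered secondary alcohol with TES, so step 10 needs only one equivalent of base.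

**Step 10**
Reactants: 15 (3R)-6-bromo-5-[2-(3,4-bis(TBSO)phenyl)ethyl]-2,2-dimethyl-3-(TESO)-7-(TIPSO)chromane
Product: 17 (3R)-5-[2-(3,4-bis(TBSO)phenyl)ethyl]-2,2-dimethyl-6-(3-methylbut-2-enyl)-3-(TESO)-7-(TIPSO)chromane, via aryllithium 16 (not isolated)
Conditions: n-BuLi (1.05 equiv), THF, −78 °C; CuBr·SMe2 (20 mol %); prenyl bromide (1.5 equiv), −78 → −20 °C
Reagents that add atoms: prenyl bromide (1-bromo-3-methylbut-2-ene), CC(C)=CCBr
Why: Lithium–bromine exchange and copper-catalysed SN2 allylation, as in step 6, install the second prenyl group at C6, and the C3 stereocentre is a silyl ether remote from the anion and is not touched.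

**Step 11**
Reactants: 17 (3R)-5-[2-(3,4-bis(TBSO)phenyl)ethyl]-2,2-dimethyl-6-(3-methylbut-2-enyl)-3-(TESO)-7-(TIPSO)chromane
Product: 18 (3R)-5-[2-(3,4-dihydroxyphenyl)ethyl]-2,2-dimethyl-6-(3-methylbut-2-enyl)chromane-3,7-diol
Conditions: TBAF (5 equiv), AcOH (5 equiv), THF, 0 °C → rt, argon
Reagents that add atoms: none
Why: Buffered fluoride cleaves all four silyl ethers by Si–F bond formation while acetic acid protects the catechol and the ortho-prenyl phenol from base- or acid-mediated side reactions, giving the target with C3 still R.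

**Compound list**
1 | 5-bromoresorcinol | Oc1cc(O)cc(Br)c1 | starting material
2 | 1-bromo-3,5-bis(MOMO)benzene | COCOc1cc(Br)cc(OCOC)c1 | intermediate
3 | 3,4-dihydroxybenzaldehyde | O=Cc1ccc(O)c(O)c1 | starting material
4 | 3,4-bis(TBSO)benzaldehyde | O=Cc1ccc(O[Si](C)(C)C(C)(C)C)c(O[Si](C)(C)C(C)(C)C)c1 | intermediate
5 | 3,4-bis(TBSO)styrene | C=Cc1ccc(O[Si](C)(C)C(C)(C)C)c(O[Si](C)(C)C(C)(C)C)c1 | intermediate
6 | B-[2-(3,4-bis(TBSO)phenyl)ethyl]-9-BBN (formed in the flask) | CC(C)(C)[Si](C)(C)Oc1ccc(CCB2C3CCCC2CCC3)cc1O[Si](C)(C)C(C)(C)C | intermediate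
7 | 1-[2-(3,4-bis(TBSO)phenyl)ethyl]-3,5-bis(MOMO)benzene | COCOc1cc(CCc2ccc(O[Si](C)(C)C(C)(C)C)c(O[Si](C)(C)C(C)(C)C)c2)cc(OCOC)c1 | intermediate
8 | 2,4-dibromo-3-[2-(3,4-bis(TBSO)phenyl)ethyl]-1,5-bis(MOMO)benzene | COCOc1cc(OCOC)c(Br)c(CCc2ccc(O[Si](C)(C)C(C)(C)C)c(O[Si](C)(C)C(C)(C)C)c2)c1Br | intermediate
9 | {3-bromo-2-[2-(3,4-bis(TBSO)phenyl)ethyl]-4,6-bis(MOMO)phenyl}lithium (formed in the flask) | COCOc1cc(OCOC)c(Br)c(CCc2ccc(O[Si](C)(C)C(C)(C)C)c(O[Si](C)(C)C(C)(C)C)c2)c1[Li] | intermediate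
10 | 2-bromo-3-[2-(3,4-bis(TBSO)phenyl)ethyl]-1,5-bis(MOMO)-4-(3-methylbut-2-enyl)benzene | COCOc1cc(OCOC)c(Br)c(CCc2ccc(O[Si](C)(C)C(C)(C)C)c(O[Si](C)(C)C(C)(C)C)c2)c1CC=C(C)C | intermediate
11 | 4-bromo-5-[2-(3,4-bis(TBSO)phenyl)ethyl]-6-(3-methylbut-2-enyl)benzene-1,3-diol | Oc1cc(O)c(Br)c(CCc2ccc(O[Si](C)(C)C(C)(C)C)c(O[Si](C)(C)C(C)(C)C)c2)c1CC=C(C)C | intermediate
12 | 4-bromo-5-[2-(3,4-bis(TBSO)phenyl)ethyl]-6-{[(2R)-3,3-dimethyloxiran-2-yl]methyl}benzene-1,3-diol (formed in the flask) | Oc1cc(O)c(Br)c(CCc2ccc(O[Si](C)(C)C(C)(C)C)c(O[Si](C)(C)C(C)(C)C)c2)c1C[C@H]1OC1(C)C | intermediate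
13 | (3R)-6-bromo-5-[2-(3,4-bis(TBSO)phenyl)ethyl]-2,2-dimethylchromane-3,7-diol | Brc1c(O)cc2c(c1CCc1ccc(O[Si](C)(C)C(C)(C)C)c(O[Si](C)(C)C(C)(C)C)c1)C[C@@H](O)C(C)(C)O2 | intermediate
14 | (3R)-6-bromo-5-[2-(3,4-bis(TBSO)phenyl)ethyl]-2,2-dimethyl-7-(TIPSO)chroman-3-ol (formed in the flask) | Brc1c(O[Si](C(C)C)(C(C)C)C(C)C)cc2c(c1CCc1ccc(O[Si](C)(C)C(C)(C)C)c(O[Si](C)(C)C(C)(C)C)c1)C[C@@H](O)C(C)(C)O2 | intermediate
15 | (3R)-6-bromo-5-[2-(3,4-bis(TBSO)phenyl)ethyl]-2,2-dimethyl-3-(TESO)-7-(TIPSO)chromane | Brc1c(O[Si](C(C)C)(C(C)C)C(C)C)cc2c(c1CCc1ccc(O[Si](C)(C)C(C)(C)C)c(O[Si](C)(C)C(C)(C)C)c1)C[C@@H](O[Si](CC)(CC)CC)C(C)(C)O2 | intermediate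
16 | (3R)-5-[2-(3,4-bis(TBSO)phenyl)ethyl]-6-lithio-2,2-dimethyl-3-(TESO)-7-(TIPSO)chromane (formed in the flask) | [Li]c1c(O[Si](C(C)C)(C(C)C)C(C)C)cc2c(c1CCc1ccc(O[Si](C)(C)C(C)(C)C)c(O[Si](C)(C)C(C)(C)C)c1)C[C@@H](O[Si](CC)(CC)CC)C(C)(C)O2 | intermediate
17 | (3R)-5-[2-(3,4-bis(TBSO)phenyl)ethyl]-2,2-dimethyl-6-(3-methylbut-2-enyl)-3-(TESO)-7-(TIPSO)chromane | CC(C)=CCc1c(O[Si](C(C)C)(C(C)C)C(C)C)cc2c(c1CCc1ccc(O[Si](C)(C)C(C)(C)C)c(O[Si](C)(C)C(C)(C)C)c1)C[C@@H](O[Si](CC)(CC)CC)C(C)(C)O2 | intermediate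
18 | (3R)-5-[2-(3,4-dihydroxyphenyl)ethyl]-2,2-dimethyl-6-(3-methylbut-2-enyl)chromane-3,7-diol (CNP0369548.1) | CC(C)=CCc1c(O)cc2c(c1CCc1ccc(O)c(O)c1)C[C@@H](O)C(C)(C)O2 | target

**Totals and risks**
Total step count: 11. Longest linear sequence: 10 steps (3 → 18, steps 2 to 11; step 1 is the side branch).

The three steps most likely to fail:

Step 4. Aqueous phosphate at 50 °C can strip the aryl silyl ethers from the catechol, and the alkylborane can be lost by protodeboronation. The fallback sets out from 5 (with 2) and comes back at 7. Heck coupling of 5 with 2 (Pd(OAc)2, P(o-tol)3, Et3N, DMF, 100 °C, an anhydrous amine base that spares the silyl ethers) gives (E)-1-[2-(3,4-bis(TBSO)phenyl)ethenyl]-3,5-bis(MOMO)benzene F1. Hydrogenation of the stilbene double bond (H2, Pd/C, EtOAc, rt) then gives 7.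

Step 8 (the proposed new reaction). The spectator phenol may aggregate the hafnium aryloxide and slow turnover, the enantioselectivity and facial sense are untested, and 5-exo closure to the dihydrobenzofuran may compete. The fallback uses known chemistry, sets out from 10 and comes back at 13. Shi epoxidation of 10 (1,2:4,5-di-O-isopropylidene-D-erythro-2,3-hexodiulo-2,6-pyranose 30 mol %, KHSO5, K2CO3, Bu4NHSO4, MeCN/CH2(OMe)2/aqueous buffer pH 10.5, 0 °C) gives 2-bromo-3-[2-(3,4-bis(TBSO)phenyl)ethyl]-4-{[(2R)-3,3-dimethyloxiran-2-yl]methyl}-1,5-bis(MOMO)benzene F2. CSA (10 mol %) in CH2Cl2 with MeOH (2 equiv) at −20 °C lets the MOM-bearing oxygen next to the epoxide open it at the tertiary carbon (6-endo) with loss of that MOM group, giving (3R)-6-bromo-5-[2-(3,4-bis(TBSO)phenyl)ethyl]-7-(MOMO)-2,2-dimethylchroman-3-ol F3. ZnBr2/n-PrSH as in step 7 then frees the C7 phenol and gives 13.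

Step 10. The aryl anion is flanked by OTIPS and the bridge, so protonation, silyl O-to-C shift or the branched SN2' product may take over. The fallback sets out from 15 and comes back at 17. Stille coupling with allyltributylstannane (Pd(P(t-Bu)3)2 5 mol %, toluene, 100 °C) gives (3R)-6-allyl-5-[2-(3,4-bis(TBSO)phenyl)ethyl]-2,2-dimethyl-3-(TESO)-7-(TIPSO)chromane F4. Cross-metathesis of that compound with 2-methylbut-2-ene (co-solvent, second-generation Grubbs catalyst 5 mol %, CH2Cl2, 40 °C) turns the allyl into the prenyl group and gives 17.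

**Further compounds**
F1 | step 4 | (E)-1-[2-(3,4-bis(TBSO)phenyl)ethenyl]-3,5-bis(MOMO)benzene | COCOc1cc(/C=C/c2ccc(O[Si](C)(C)C(C)(C)C)c(O[Si](C)(C)C(C)(C)C)c2)cc(OCOC)c1
F2 | step 8 | 2-bromo-3-[2-(3,4-bis(TBSO)phenyl)ethyl]-4-{[(2R)-3,3-dimethyloxiran-2-yl]methyl}-1,5-bis(MOMO)benzene | COCOc1cc(OCOC)c(Br)c(CCc2ccc(O[Si](C)(C)C(C)(C)C)c(O[Si](C)(C)C(C)(C)C)c2)c1C[C@H]1OC1(C)C
F3 | step 8 | (3R)-6-bromo-5-[2-(3,4-bis(TBSO)phenyl)ethyl]-7-(MOMO)-2,2-dimethylchroman-3-ol | Brc1c(OCOC)cc2c(c1CCc1ccc(O[Si](C)(C)C(C)(C)C)c(O[Si](C)(C)C(C)(C)C)c1)C[C@@H](O)C(C)(C)O2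
F4 | step 10 | (3R)-6-allyl-5-[2-(3,4-bis(TBSO)phenyl)ethyl]-2,2-dimethyl-3-(TESO)-7-(TIPSO)chromane | C=CCc1c(O[Si](C(C)C)(C(C)C)C(C)C)cc2c(c1CCc1ccc(O[Si](C)(C)C(C)(C)C)c(O[Si](C)(C)C(C)(C)C)c1)C[C@@H](O[Si](CC)(CC)CC)C(C)(C)O2
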